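**Retrosynthetic overview**

- The target is a 2-oxaspiro[4.5]deca-6,9-dien-8-one. Ring B is the oxolane C1–O2–C3–C4–C5: C1 carries the chain C1′(OAr)–C2′H2OH, C3 the guaiacyl group, C4 the hydroxymethyl carbon C4a. It is spiro-fused at C5 to ring A, the dienone C6=C7(OMe)–C8(=O)–C9=C10.
- The feature used: C1(O2)–C1′(O)–C2′(O) is a 2,3-epoxy alcohol in disguise, and the C1 and C3 substituents lie trans across O2.
- Disconnections: C1′–OAr (Mitsunobu inversion with the dihydroconiferyl phenol), then O2–C1 (5-exo opening of a Sharpless trans-epoxide by the C3 hydroxyl). The dienone comes from an enone by C7 hydroxylation, oxidation and O-methylation; C3–C4 from an Evans syn-aldol; C5 from an enantioselective Diels–Alder reaction followed by Horner–Wadsworth–Emmons olefination.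
- Ring order: ring A first (Diels–Alder), ring B second (key step); the dienone is completed before ring B closes and the aryl ether is attached last.

Key step: step 19

Remark: (R,R)-1-naphthyl-TADDOL is assumed to give the (R)-configured cycloadduct in step 4; if the sense proves opposite, the (S,S)-catalyst is used and nothing else changes.

Abbreviations: TBS = tert-butyldimethylsilyl, TES = triethylsilyl, Ar = 4-(TBSO)-3-methoxyphenyl. Locants C1–C10, C1′, C2′ and C4a are those of the overview and are used for all intermediates.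

**Route**

Step 1
Reactants: 1 vanillin
Product: 2 4-(tert-butyldimethylsilyloxy)-3-methoxybenzaldehyde
Conditions: TBSCl, imidazole, DMF, 0 °C to rt
Reagents that add atoms: tert-butyldimethylsilyl chloride, CC(C)(C)[Si](C)(C)Cl
Why: Imidazole-promoted O-silylation of the phenol should proceed cleanly and leaves the aldehyde free for the aldol reaction.

Step 2
Reactants: 3 dihydroconiferyl alcohol
Product: 5 4-[3-(tert-butyldimethylsilyloxy)propyl]-2-methoxyphenol, via bis-TBS ether 4 (not isolated)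
Conditions: TBSCl (2.4 equiv), imidazole, DMF, rt; then MeOH, K2CO3 (0.3 equiv), rt
Reagents that add atoms: tert-butyldimethylsilyl chloride, CC(C)(C)[Si](C)(C)Cl
Why: Exhaustive silylation followed by selective desilylation (carbonate-catalysed methanolysis cleaves an aryl silyl ether much faster than an alkyl one) should leave only the phenol free.

Step 3
Reactants: 6 tert-butyl 4-oxobutanoate
Product: 7 tert-butyl 3-formylbut-3-enoate
Conditions: aq. CH2O (37%), pyrrolidine (10 mol %), EtCO2H (10 mol %), i-PrOH, 45 °C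
Reagents that add atoms: formaldehyde, C=O
Why: Amine-catalysed Mannich condensation and elimination (α-methylenation of an aldehyde) should give the 2-substituted acrolein, which is used at once so that the double bond does not drift into conjugation with the ester.

Step 4
Reactants: 7 tert-butyl 3-formylbut-3-enoate; 8 (E)-3-(tert-butyldimethylsilyloxy)-N,N-dimethylbuta-1,3-dien-1-amine (Rawal diene); 9 triethyl phosphonoacetate
Product: 11 ethyl (E)-3-[(1S)-1-(2-tert-butoxy-2-oxoethyl)-2-(dimethylamino)-4-(TBSO)cyclohex-3-en-1-yl]prop-2-enoate, via cycloadduct aldehyde 10 (not isolated)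
Conditions: (4R,5R)-2,2-dimethyl-α,α,α′,α′-tetra(1-naphthyl)-1,3-dioxolane-4,5-dimethanol (20 mol %), PhMe, −80 °C; then 9/NaH (preformed in THF), −78 °C to rt
Reagents that add atoms: none
Why: The hydrogen-bond-catalysed Diels–Alder reaction of a 1-amino-3-siloxy diene with a 2-substituted acrolein should join the amino carbon to the acrolein α-carbon and set C5 through the exposed face of the TADDOL-bound formyl group, after which Horner–Wadsworth–Emmons olefination of the non-enolisable aldehyde gives the E-enoate.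

Step 5
Reactants: 11 cycloadduct enoate
Product: 13 2-{(1R)-1-[(E)-3-ethoxy-3-oxoprop-1-en-1-yl]-4-oxocyclohex-2-en-1-yl}acetic acid, via enone tert-butyl ester 12 (not isolated)
Conditions: TFA/CH2Cl2 (1:3), H2O (2 equiv), 0 °C to rt
Reagents that add atoms: none
Why: Acid hydrolysis of the silyl enol ether with β-elimination of dimethylamine should give the C9=C10 enone, whose double bond cannot move because C5 is quaternary, and the same acid cleaves the tert-butyl ester by loss of isobutene.

Step 6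
Reactants: 13 enone acid; 14 (S)-4-benzyl-1,3-oxazolidin-2-one
Product: 16 N-acyl oxazolidinone of 13, via mixed pivalic anhydride 15 (not isolated)
Conditions: PivCl, Et3N, THF, −20 °C; then 14, LiCl, −20 °C to rt
Reagents that add atoms: none
Why: N-Acylation of the oxazolidinone through the mixed pivalic anhydride should occur at the less hindered carbonyl under LiCl/Et3N conditions that spare the enone and the enoate.

Step 7
Reactants: 16 N-acyl oxazolidinone
Product: 17 C8 ethylene ketal of 16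
Conditions: (TMSOCH2)2, TMSOTf (5 mol %), CH2Cl2, −78 to −20 °C; pyridine quench
Reagents that add atoms: 1,2-bis(trimethylsilyloxy)ethane, C[Si](C)(C)OCCO[Si](C)(C)C
Why: Noyori ketalisation should mask the ketone against enolisation and hydride without double-bond migration, since the γ-carbon C5 carries no hydrogen.

Step 8
Reactants: 17 ketal imide; 2 4-(tert-butyldimethylsilyloxy)-3-methoxybenzaldehyde
Product: 19 syn-aldol adduct with C4 (S) and C3 (S), via dibutylboron Z-enolate 18 (not isolated)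
Conditions: Bu2BOTf, i-Pr2NEt, CH2Cl2, −78 to 0 °C; then 2, −78 to 0 °C; pH 7 buffer, MeOH, H2O2, 0 °C
Reagents that add atoms: none
Why: In this Evans syn-aldol reaction the Z-boron enolate should react through a Zimmerman–Traxler chair on the face away from the benzyl group of the (S)-auxiliary, which sets C4 and C3 as the syn pair needed for the trans C3/C4 relation of the oxolane and turns any C5 epimer left from step 4 into a separable diastereomer.

Step 9
Reactants: 19 aldol adduct
Product: 20 C3,C4a-diol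
Conditions: LiBH4, MeOH (1 equiv), THF, 0 °C
Reagents that add atoms: none
Why: Reductive cleavage of the N-acyl oxazolidinone by LiBH4 is faster than reduction of the conjugated ethyl ester and should release C4a as the primary alcohol.

Step 10
Reactants: 20 diol
Product: 22 C4a-O-TBS C3-O-TES ether, via mono-TBS ether 21 (not isolated)
Conditions: TBSCl (1.05 equiv), imidazole, CH2Cl2, 0 °C; then TESOTf, 2,6-lutidine, −78 to 0 °C
Reagents that add atoms: tert-butyldimethylsilyl chloride, CC(C)(C)[Si](C)(C)Cl; triethylsilyl trifluoromethanesulfonate, CC[Si](CC)(CC)OS(=O)(=O)C(F)(F)F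
Why: In this selective silylation TBSCl should take the primary C4a alcohol, and the hindered benzylic C3 alcohol is then capped by the more reactive silyl triflate as a TES ether that can later be removed beside TBS ethers.

Step 11
Reactants: 22 bis-silyl ether
Product: 23 (E)-allylic alcohol (C1=C1′–C2′H2OH)
Conditions: i-Bu2AlH (2.5 equiv), CH2Cl2, −78 °C; Rochelle salt work-up
Reagents that add atoms: none
Why: 1,2-Reduction of the α,β-unsaturated ester by i-Bu2AlH should give the E-allylic alcohol while the ketal and the silyl ethers are inert.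

Step 12
Reactants: 23 allylic alcohol ketal
Product: 24 enone allylic alcohol
Conditions: PPTS (0.2 equiv), acetone/H2O (10:1), rt
Reagents that add atoms: water, O
Why: Mild acid hydrolysis of the allylic ketal should restore the enone under conditions that the hindered TES ether and the TBS ethers survive.

Step 13
Reactants: 24 enone allylic alcohol
Product: 25 epoxy alcohol with C1 (R) and C1′ (R)
Conditions: Ti(OiPr)4 (0.2 equiv), D-(−)-diethyl tartrate (0.25 equiv), t-BuOOH (2 equiv, in decane), 4 Å MS, CH2Cl2, −20 °C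
Reagents that add atoms: tert-butyl hydroperoxide, CC(C)(C)OO
Why: In the Sharpless asymmetric epoxidation the titanium D-tartrate complex should deliver oxygen to one face of the E-allylic alcohol under reagent control, giving the (2R,3R)-epoxy alcohol (the mirror image of the (2S,3S) outcome of L-tartrate) and so setting C1 and C1′, while the electron-poor enone is untouched.

Step 14
Reactants: 25 epoxy alcohol
Product: 26 C2′-O-TBS epoxy enone
Conditions: TBSCl, imidazole, CH2Cl2, 0 °C
Reagents that add atoms: tert-butyldimethylsilyl chloride, CC(C)(C)[Si](C)(C)Cl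
Why: Silylation of the primary epoxy alcohol under neutral imidazole conditions should not trigger Payne rearrangement.

Step 15
Reactants: 26 epoxy enone
Product: 28 C7-hydroxy enone (both C7 epimers), via potassium dienolate 27 (not isolated)
Conditions: KN(SiMe3)2, THF, −78 °C; then 3-phenyl-2-(phenylsulfonyl)oxaziridine, −78 °C; AcOH quench
Reagents that add atoms: 3-phenyl-2-(phenylsulfonyl)oxaziridine, O=S(=O)(c1ccccc1)N1OC1c1ccccc1
Why: In this Davis α-hydroxylation deprotonation can occur only at C7, because quaternary C5 leaves no γ-hydrogen, and the new C7 carbinol centre is erased in the next step.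

Step 16
Reactants: 28 C7-hydroxy enone
Product: 30 diosphenol (7-hydroxy-2,5-dienone), via ene-dione 29 (not isolated)
Conditions: Dess–Martin periodinane, pyridine, CH2Cl2, 0 °C to rt
Reagents that add atoms: none
Why: Dess–Martin oxidation of the α-hydroxy ketone gives the 1,2-dione, which can enolise only towards C6 and should therefore settle as the C6=C7(OH) dienone.

Step 17
Reactants: 30 diosphenol
Product: 31 7-methoxy dienone with C3-O-TES
Conditions: MeI, Ag2O, MeCN, rt, dark
Reagents that add atoms: iodomethane, CI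
Why: O-Methylation of the acidic enol under non-basic silver oxide conditions should spare the aryl silyl ether, and C-methylation at C6 is blocked by the adjacent quaternary C5.

Step 18
Reactants: 31 C3-O-TES dienone epoxide
Product: 32 dienone trans-epoxide with free C3 benzylic alcohol
Conditions: HF·pyridine, pyridine, THF, 0 °C
Reagents that add atoms: none
Why: In this selective desilylation buffered HF·pyridine should cleave the TES ether well before the primary and aryl TBS ethers, and the pyridine buffer keeps the epoxide closed.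

Step 19
Reactants: 32 hydroxy epoxide
Product: 33 spirodienone oxolane with C1′ (R) carbinol
Conditions: 10-camphorsulfonic acid (10 mol %), CH2Cl2, −20 to 0 °C; Et3N quench
Reagents that add atoms: none
Why: The sulfonic acid activates the epoxide oxygen and the C3 hydroxyl attacks C1 from the side opposite the C1–O bond, so that O2–C1 forms with inversion and the epoxide oxygen becomes the C1′ hydroxyl; the closest known reaction type is the acid-catalysed cyclisation of hydroxy epoxides (2,3-epoxy alcohol derivatives) to 2-substituted oxolanes. The oxolane, ring B, closes in the 5-exo-tet mode. The new centre C1 (S) is controlled by the epoxide carbon that the Sharpless reagent fixed as R, which forces the C1 side chain trans to the C3 aryl group across O2, and C1′ is carried over unchanged as the R carbinol. The step needs attack at C1 and not 6-endo at C1′, which the five-membered transition state and the inductive deactivation of C1′ by the neighbouring silyloxymethyl group should secure. It also needs the opening to outrun conjugate addition of the C3 hydroxyl to C10; that addition is reversible under acid whereas the epoxide opening is not, so the material should drain to 33. Catalytic acid at low temperature in a non-nucleophilic solvent is chosen so that the TBS ethers and the electron-rich benzylic C3–O bond are not ionised.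

Step 20
Reactants: 33 spirodienone carbinol; 5 4-[3-(tert-butyldimethylsilyloxy)propyl]-2-methoxyphenol
Product: 34 C1′ (S) aryl ether, fully silylated target
Conditions: PPh3, DIAD, PhMe, 0 °C to rt
Reagents that add atoms: none
Why: In this Mitsunobu etherification the alkoxyphosphonium ion of the C1′ carbinol should be displaced by the phenolate of 5 with inversion, which gives the C1′ configuration of the target.

Step 21
Reactants: 34 silylated aryl ether
Product: 35 target CNP0252711.1
Conditions: Bu4NF, AcOH (1:1), THF, 0 °C to rt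
Reagents that add atoms: none
Why: Fluoride-mediated cleavage of the four TBS ethers is buffered with acetic acid so that neither conjugate addition of the freed alcohols to the dienone nor quinone methide formation at the p-hydroxybenzylic C3–O2 bond is promoted by base.

**Compound list**

1 | vanillin | COc1cc(C=O)ccc1O | starting material
2 | 4-(tert-butyldimethylsilyloxy)-3-methoxybenzaldehyde | COc1cc(C=O)ccc1O[Si](C)(C)C(C)(C)C | intermediate
3 | dihydroconiferyl alcohol, 4-(3-hydroxypropyl)-2-methoxyphenol | COc1cc(CCCO)ccc1O | starting material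
4 | bis-TBS ether of 3 | COc1cc(CCCO[Si](C)(C)C(C)(C)C)ccc1O[Si](C)(C)C(C)(C)C | intermediate
5 | 4-[3-(tert-butyldimethylsilyloxy)propyl]-2-methoxyphenol | COc1cc(CCCO[Si](C)(C)C(C)(C)C)ccc1O | intermediate
6 | tert-butyl 4-oxobutanoate | O=CCCC(=O)OC(C)(C)C | starting material
7 | tert-butyl 3-formylbut-3-enoate | C=C(C=O)CC(=O)OC(C)(C)C | intermediate
8 | (E)-3-(tert-butyldimethylsilyloxy)-N,N-dimethylbuta-1,3-dien-1-amine (Rawal diene) | C=C(O[Si](C)(C)C(C)(C)C)/C=C/N(C)C | starting material
9 | triethyl phosphonoacetate | CCOC(=O)CP(=O)(OCC)OCC | starting material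
10 | tert-butyl 2-[(1R)-2-(dimethylamino)-1-formyl-4-(TBSO)cyclohex-3-en-1-yl]acetate, both epimers at the amino carbon | O=C[C@@]1(CC(=O)OC(C)(C)C)CCC(O[Si](C)(C)C(C)(C)C)=CC1N(C)C | intermediate
11 | ethyl (E)-3-[(1S)-1-(2-tert-butoxy-2-oxoethyl)-2-(dimethylamino)-4-(TBSO)cyclohex-3-en-1-yl]prop-2-enoate, both epimers at the amino carbon | CCOC(=O)/C=C/[C@@]1(CC(=O)OC(C)(C)C)CCC(O[Si](C)(C)C(C)(C)C)=CC1N(C)C | intermediate
12 | ethyl (E)-3-[(1R)-1-(2-tert-butoxy-2-oxoethyl)-4-oxocyclohex-2-en-1-yl]prop-2-enoate | O=C1C=C[C@](/C=C/C(=O)OCC)(CC(=O)OC(C)(C)C)CC1 | intermediate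
13 | 2-{(1R)-1-[(E)-3-ethoxy-3-oxoprop-1-en-1-yl]-4-oxocyclohex-2-en-1-yl}acetic acid | O=C1C=C[C@](/C=C/C(=O)OCC)(CC(=O)O)CC1 | intermediate
14 | (S)-4-benzyl-1,3-oxazolidin-2-one | O=C1OC[C@H](Cc2ccccc2)N1 | starting material
15 | mixed anhydride of 13 with pivalic acid | O=C1C=C[C@](/C=C/C(=O)OCC)(CC(=O)OC(=O)C(C)(C)C)CC1 | intermediate
16 | ethyl (E)-3-[(1R)-1-{2-[(4S)-4-benzyl-2-oxo-1,3-oxazolidin-3-yl]-2-oxoethyl}-4-oxocyclohex-2-en-1-yl]prop-2-enoate | O=C1C=C[C@](/C=C/C(=O)OCC)(CC(=O)N2C(=O)OC[C@@H]2Cc2ccccc2)CC1 | intermediate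
17 | C8 ethylene ketal of 16 (1,4-dioxaspiro[4.5]dec-6-ene), C5 unchanged | O1CCOC12C=C[C@](/C=C/C(=O)OCC)(CC(=O)N3C(=O)OC[C@@H]3Cc3ccccc3)CC2 | intermediate
18 | Z-dibutylboron enolate of 17 (C4=C4a, O–BBu2 cis to C5) | O1CCOC12C=C[C@](/C=C/C(=O)OCC)(/C=C(\OB(CCCC)CCCC)N3C(=O)OC[C@@H]3Cc3ccccc3)CC2 | intermediate
19 | syn-aldol adduct: 17 with C4 (S) bearing CH(OH)Ar, C3 (S) | O1CCOC12C=C[C@](/C=C/C(=O)OCC)([C@H](C(=O)N3C(=O)OC[C@@H]3Cc3ccccc3)[C@H](O)c3ccc(O[Si](C)(C)C(C)(C)C)c(OC)c3)CC2 | intermediate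
20 | diol: auxiliary of 19 replaced by C4a H2OH, C3 OH free, ketal and enoate kept | O1CCOC12C=C[C@](/C=C/C(=O)OCC)([C@H](CO)[C@H](O)c3ccc(O[Si](C)(C)C(C)(C)C)c(OC)c3)CC2 | intermediate
21 | 20 with C4a O-TBS | O1CCOC12C=C[C@](/C=C/C(=O)OCC)([C@H](CO[Si](C)(C)C(C)(C)C)[C@H](O)c3ccc(O[Si](C)(C)C(C)(C)C)c(OC)c3)CC2 | intermediate
22 | 21 with C3 O-TES | O1CCOC12C=C[C@](/C=C/C(=O)OCC)([C@H](CO[Si](C)(C)C(C)(C)C)[C@H](O[Si](CC)(CC)CC)c3ccc(O[Si](C)(C)C(C)(C)C)c(OC)c3)CC2 | intermediate
23 | (E)-allylic alcohol: enoate of 22 reduced to C1=C1′–C2′H2OH | O1CCOC12C=C[C@](/C=C/CO)([C@H](CO[Si](C)(C)C(C)(C)C)[C@H](O[Si](CC)(CC)CC)c3ccc(O[Si](C)(C)C(C)(C)C)c(OC)c3)CC2 | intermediate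
24 | enone: 23 with the C8 ketal removed | O=C1C=C[C@](/C=C/CO)([C@H](CO[Si](C)(C)C(C)(C)C)[C@H](O[Si](CC)(CC)CC)c2ccc(O[Si](C)(C)C(C)(C)C)c(OC)c2)CC1 | intermediate
25 | (C1 R, C1′ R)-trans-epoxy alcohol of 24 | O=C1C=C[C@]([C@H]2O[C@@H]2CO)([C@H](CO[Si](C)(C)C(C)(C)C)[C@H](O[Si](CC)(CC)CC)c2ccc(O[Si](C)(C)C(C)(C)C)c(OC)c2)CC1 | intermediate
26 | 25 with C2′ O-TBS | O=C1C=C[C@]([C@H]2O[C@@H]2CO[Si](C)(C)C(C)(C)C)([C@H](CO[Si](C)(C)C(C)(C)C)[C@H](O[Si](CC)(CC)CC)c2ccc(O[Si](C)(C)C(C)(C)C)c(OC)c2)CC1 | intermediate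
27 | potassium cross-conjugated dienolate of 26 (C8 O−, C7=C8) | [K+].[O-]C1=CC[C@@]([C@H]2O[C@@H]2CO[Si](C)(C)C(C)(C)C)([C@H](CO[Si](C)(C)C(C)(C)C)[C@H](O[Si](CC)(CC)CC)c2ccc(O[Si](C)(C)C(C)(C)C)c(OC)c2)C=C1 | intermediate
28 | 26 with OH at C7, both C7 epimers | O=C1C=C[C@]([C@H]2O[C@@H]2CO[Si](C)(C)C(C)(C)C)([C@H](CO[Si](C)(C)C(C)(C)C)[C@H](O[Si](CC)(CC)CC)c2ccc(O[Si](C)(C)C(C)(C)C)c(OC)c2)CC1O | intermediate
29 | C7,C8-dione (cyclohex-5-ene-1,2-dione) from 28 | O=C1C=C[C@]([C@H]2O[C@@H]2CO[Si](C)(C)C(C)(C)C)([C@H](CO[Si](C)(C)C(C)(C)C)[C@H](O[Si](CC)(CC)CC)c2ccc(O[Si](C)(C)C(C)(C)C)c(OC)c2)CC1=O | intermediate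
30 | diosphenol: C6=C7(OH) dienone tautomer of 29 | OC1=C[C@]([C@H]3O[C@@H]3CO[Si](C)(C)C(C)(C)C)(C=CC1=O)[C@H](CO[Si](C)(C)C(C)(C)C)[C@H](O[Si](CC)(CC)CC)c1ccc(O[Si](C)(C)C(C)(C)C)c(OC)c1 | intermediate
31 | 7-methoxy dienone trans-epoxide with C3 O-TES | COC1=C[C@]([C@H]3O[C@@H]3CO[Si](C)(C)C(C)(C)C)(C=CC1=O)[C@H](CO[Si](C)(C)C(C)(C)C)[C@H](O[Si](CC)(CC)CC)c1ccc(O[Si](C)(C)C(C)(C)C)c(OC)c1 | intermediate
32 | key-step precursor: 7-methoxy dienone trans-epoxide with free C3 benzylic alcohol | COC1=C[C@]([C@H]3O[C@@H]3CO[Si](C)(C)C(C)(C)C)(C=CC1=O)[C@H](CO[Si](C)(C)C(C)(C)C)[C@H](O)c1ccc(O[Si](C)(C)C(C)(C)C)c(OC)c1 | intermediate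
33 | key-step product: spirodienone oxolane, C1 (S), C1′ (R) carbinol | COC1=C[C@]2(C=CC1=O)[C@H](CO[Si](C)(C)C(C)(C)C)[C@@H](c1ccc(O[Si](C)(C)C(C)(C)C)c(OC)c1)O[C@@H]2[C@@H](CO[Si](C)(C)C(C)(C)C)O | intermediate
34 | C1′ (S) aryl ether, tetra-TBS derivative of the target | COC1=C[C@]2(C=CC1=O)[C@H](CO[Si](C)(C)C(C)(C)C)[C@@H](c1ccc(O[Si](C)(C)C(C)(C)C)c(OC)c1)O[C@@H]2[C@H](CO[Si](C)(C)C(C)(C)C)Oc1ccc(CCCO[Si](C)(C)C(C)(C)C)cc1OC | intermediate
35 | CNP0252711.1, (1S,3S,4R,5S)-configured spirodienone with (1′S) aryl ether | COC1=C[C@]2(C=CC1=O)[C@H](CO)[C@@H](c1ccc(O)c(OC)c1)O[C@@H]2[C@H](CO)Oc1ccc(CCCO)cc1OC | target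

**Step count and risks**

Total steps: 21. Longest linear sequence: 19 steps (steps 3 to 21, from 6).

Steps most likely to fail:

1. Step 19. Backside attack at the neopentylic C1 may be slow. That would leave room for reversible conjugate addition of the C3 hydroxyl to C10, for 6-endo opening at C1′, or for acid-induced ionisation at the electron-rich benzylic C3. Fallback: close the oxolane before any Michael acceptor exists, setting out from 23 and coming back at 34.
   - Sharpless epoxidation of 23 (Ti(OiPr)4, D-(−)-diethyl tartrate, t-BuOOH) would give the ketal epoxy alcohol F1.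
   - TBSCl/imidazole would give its silyl ether F2.
   - Buffered HF·pyridine would give the ketal C3 alcohol F3.
   - Catalytic camphorsulfonic acid in CH2Cl2 would close the ring to the spiro ketal carbinol F4.
   - Mitsunobu reaction with 5 would give the ketal aryl ether F5.
   - PPTS in aqueous acetone would give the enone aryl ether F6.
   - KN(SiMe3)2 and the sulfonyloxaziridine would give the C7 carbinol F7.
   - Dess–Martin oxidation would give the diosphenol F8.
   - MeI/Ag2O would then give 34.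

2. Step 20. Activation of the hindered C1′ carbinol may be sluggish, and elimination or participation of the ring oxygen O2 (retention or ring expansion) may compete with direct displacement. Fallback from 33 back to 34: Tf2O and 2,6-di-tert-butyl-4-methylpyridine at −78 °C would give the C1′ triflate F9. It would then be displaced with inversion by the preformed potassium phenolate of 5 (KN(SiMe3)2, 18-crown-6, THF, −40 °C).

3. Step 8. The enolate carbon is neopentylic, so addition to the electron-rich aldehyde may stall, and Bu2BOTf may open the allylic ketal. Fallback by acylation and chelation-controlled reduction, setting out from 13 and 2 and coming back at 20.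
   - 13 would be coupled with (R)-4-benzyl-1,3-oxazolidin-2-one (PivCl, Et3N, LiCl) to the enantiomeric-auxiliary imide F10. The enantiomeric auxiliary is needed because the chelated sodium enolate reacts on the face opposite to that used by the boron enolate.
   - Noyori ketalisation would give its ketal F11.
   - 2 would be oxidised (NaClO2, NaH2PO4, 2-methylbut-2-ene) to the benzoic acid F12 and converted with oxalyl chloride into the acid chloride F13.
   - The sodium enolate of F11 (NaN(SiMe3)2, THF, −78 °C) would be C-acylated by F13 to the β-keto imide F14.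
   - Zn(BH4)2 would reduce F14 to the syn carbinol F15.
   - LiBH4 would release the diol 20.

**Further compounds**

F1 | step 19 | ketal epoxy alcohol (C1 R, C1′ R) from 23 | O1CCOC12C=C[C@]([C@H]3O[C@@H]3CO)([C@H](CO[Si](C)(C)C(C)(C)C)[C@H](O[Si](CC)(CC)CC)c3ccc(O[Si](C)(C)C(C)(C)C)c(OC)c3)CC2
F2 | step 19 | C2′ O-TBS ether of F1 | O1CCOC12C=C[C@]([C@H]3O[C@@H]3CO[Si](C)(C)C(C)(C)C)([C@H](CO[Si](C)(C)C(C)(C)C)[C@H](O[Si](CC)(CC)CC)c3ccc(O[Si](C)(C)C(C)(C)C)c(OC)c3)CC2
F3 | step 19 | ketal epoxide with free C3 alcohol | O1CCOC12C=C[C@]([C@H]3O[C@@H]3CO[Si](C)(C)C(C)(C)C)([C@H](CO[Si](C)(C)C(C)(C)C)[C@H](O)c3ccc(O[Si](C)(C)C(C)(C)C)c(OC)c3)CC2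
F4 | step 19 | spiro oxolane C8 ketal with C1′ (R) carbinol | O1CCOC13C=C[C@@]2(CC3)[C@H](CO[Si](C)(C)C(C)(C)C)[C@@H](c3ccc(O[Si](C)(C)C(C)(C)C)c(OC)c3)O[C@@H]2[C@@H](CO[Si](C)(C)C(C)(C)C)O
F5 | step 19 | spiro oxolane C8 ketal with C1′ (S) aryl ether | O1CCOC13C=C[C@@]2(CC3)[C@H](CO[Si](C)(C)C(C)(C)C)[C@@H](c3ccc(O[Si](C)(C)C(C)(C)C)c(OC)c3)O[C@@H]2[C@H](CO[Si](C)(C)C(C)(C)C)Oc2ccc(CCCO[Si](C)(C)C(C)(C)C)cc2OC
F6 | step 19 | spiro oxolane enone aryl ether | O=C1C=C[C@@]2(CC1)[C@H](CO[Si](C)(C)C(C)(C)C)[C@@H](c1ccc(O[Si](C)(C)C(C)(C)C)c(OC)c1)O[C@@H]2[C@H](CO[Si](C)(C)C(C)(C)C)Oc1ccc(CCCO[Si](C)(C)C(C)(C)C)cc1OC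
F7 | step 19 | C7-hydroxy derivative of F6, both C7 epimers | O=C1C=C[C@@]2(CC1O)[C@H](CO[Si](C)(C)C(C)(C)C)[C@@H](c1ccc(O[Si](C)(C)C(C)(C)C)c(OC)c1)O[C@@H]2[C@H](CO[Si](C)(C)C(C)(C)C)Oc1ccc(CCCO[Si](C)(C)C(C)(C)C)cc1OC
F8 | step 19 | diosphenol (C6=C7(OH) dienone) from F7 | O=C1C=C[C@@]2(C=C1O)[C@H](CO[Si](C)(C)C(C)(C)C)[C@@H](c1ccc(O[Si](C)(C)C(C)(C)C)c(OC)c1)O[C@@H]2[C@H](CO[Si](C)(C)C(C)(C)C)Oc1ccc(CCCO[Si](C)(C)C(C)(C)C)cc1OC
F9 | step 20 | C1′ triflate of 33 | COC1=C[C@]2(C=CC1=O)[C@H](CO[Si](C)(C)C(C)(C)C)[C@@H](c1ccc(O[Si](C)(C)C(C)(C)C)c(OC)c1)O[C@@H]2[C@@H](CO[Si](C)(C)C(C)(C)C)OS(=O)(=O)C(F)(F)F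
F10 | step 8 | imide of 13 with (R)-4-benzyl-1,3-oxazolidin-2-one | O=C1C=C[C@](/C=C/C(=O)OCC)(CC(=O)N2C(=O)OC[C@H]2Cc2ccccc2)CC1
F11 | step 8 | C8 ethylene ketal of F10 | O1CCOC12C=C[C@](/C=C/C(=O)OCC)(CC(=O)N3C(=O)OC[C@H]3Cc3ccccc3)CC2
F12 | step 8 | 4-(tert-butyldimethylsilyloxy)-3-methoxybenzoic acid | COc1cc(C(=O)O)ccc1O[Si](C)(C)C(C)(C)C
F13 | step 8 | 4-(tert-butyldimethylsilyloxy)-3-methoxybenzoyl chloride | COc1cc(C(=O)Cl)ccc1O[Si](C)(C)C(C)(C)C
F14 | step 8 | β-keto imide: F11 acylated at C4 with the aroyl group | O1CCOC12C=C[C@](/C=C/C(=O)OCC)([C@H](C(=O)N3C(=O)OC[C@H]3Cc3ccccc3)C(=O)c3ccc(O[Si](C)(C)C(C)(C)C)c(OC)c3)CC2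
F15 | step 8 | syn β-hydroxy imide carrying the (R)-auxiliary, C3 and C4 as in 19 | O1CCOC12C=C[C@](/C=C/C(=O)OCC)([C@H](C(=O)N3C(=O)OC[C@H]3Cc3ccccc3)[C@H](O)c3ccc(O[Si](C)(C)C(C)(C)C)c(OC)c3)CC2
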